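**Plan**
- The last bond cut is N1–S: the free indole is released from its N-tosyl derivative.
- The pyrrole ring is then cut on both sides of C2 (N1–C2 and C2–C3). C2 is one carbon bonded only to N1, C3 and bromine, so it is at the oxidation level of a trihalomethane and is traced to bromoform. The C3–C3a…C7a–N1 unit is traced to an N-tosyl 2-(chloromethyl)-3,5-dibromoaniline, a latent aza-ortho-quinone methide.
- That sulfonanilide goes back by functional-group changes (CH2Cl from CH2OH from CH2Br from CH3; NHTs from NH2 from NO2) to a commercial bromonitrotoluene; the later C4–Br enters by ring bromination ortho to the methyl group.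
- Forward: the benzene ring is bought and dressed in six steps; the pyrrole ring, the only ring made, arises in step 7 with C2–C3 formed first and N1–C2 second; detosylation ends the route.
- The target is achiral, with no stereocentre and no stereogenic double bond, so no stereocontrol is needed.

Key step: step 7

Remark: the in-flask intermediates of the key step are drawn as neutral species, although the open-chain ones are present as cesium sulfonamidates.

**Step 1**
Reactants: 1 4-bromo-2-nitrotoluene
Product: 2 2,4-dibromo-6-nitrotoluene
Conditions: NBS (1.1 equiv), conc. H2SO4, 60 °C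
Reagents that add atoms: N-bromosuccinimide, O=C1CCC(=O)N1Br
Why: Electrophilic aromatic bromination with NBS in sulfuric acid, the usual method for deactivated arenes, should go to the one free position that is ortho to the methyl donor and meta to the nitro group, the other two free positions being ortho or para to NO2.

**Step 2**
Reactants: 2 2,4-dibromo-6-nitrotoluene
Product: 3 2,4-dibromo-6-nitrobenzyl bromide
Conditions: NBS (1.1 equiv), azobisisobutyronitrile (cat.), PhCF3, reflux
Reagents that add atoms: N-bromosuccinimide, O=C1CCC(=O)N1Br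
Why: Wohl–Ziegler radical bromination of the benzylic methyl group, as is routine for 2-bromo-6-nitrotoluene, should work because the electron-poor ring is inert to NBS under radical conditions.

**Step 3**
Reactants: 3 2,4-dibromo-6-nitrobenzyl bromide
Product: 4 (2,4-dibromo-6-nitrophenyl)methanol
Conditions: CaCO3, 1,4-dioxane/H2O (1:1), reflux
Reagents that add atoms: water, O
Why: SN2 hydrolysis of the benzylic bromide with CaCO3 as acid scavenger is a standard route to 2-nitrobenzyl alcohols and leaves the nitro group and the aryl bromides (both meta to NO2, hence not activated for SNAr) untouched.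

**Step 4**
Reactants: 4 (2,4-dibromo-6-nitrophenyl)methanol
Product: 5 (2-amino-4,6-dibromophenyl)methanol
Conditions: Fe powder, NH4Cl, EtOH/H2O (4:1), 80 °C
Reagents that add atoms: none
Why: Béchamp-type reduction with iron under near-neutral conditions is chemoselective for the nitro group over aryl C–Br bonds and the benzylic alcohol.

**Step 5**
Reactants: 5 (2-amino-4,6-dibromophenyl)methanol
Product: 6 N-[3,5-dibromo-2-(hydroxymethyl)phenyl]-4-methylbenzenesulfonamide
Conditions: TsCl (1.05 equiv), pyridine, CH2Cl2, 0 °C to rt
Reagents that add atoms: 4-methylbenzenesulfonyl chloride, Cc1ccc(cc1)S(=O)(=O)Cl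
Why: N-sulfonylation should be selective because the aniline nitrogen is far more nucleophilic toward TsCl in pyridine than the hindered, neutral benzylic alcohol, as in the usual preparation of N-tosyl 2-aminobenzyl alcohols.

**Step 6**
Reactants: 6 N-[3,5-dibromo-2-(hydroxymethyl)phenyl]-4-methylbenzenesulfonamide
Product: 7 N-[3,5-dibromo-2-(chloromethyl)phenyl]-4-methylbenzenesulfonamide
Conditions: SOCl2 (1.5 equiv), CH2Cl2, 0 °C to rt
Reagents that add atoms: thionyl chloride, O=S(Cl)Cl
Why: Deoxychlorination of the benzylic alcohol with thionyl chloride is the standard preparation of N-(2-chloromethylaryl)sulfonamides, and the sulfonamide N–H is inert to the reagent.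

**Step 7**
Reactants: 7 N-[3,5-dibromo-2-(chloromethyl)phenyl]-4-methylbenzenesulfonamide; 8 bromoform
Product: 13 2,4,6-tribromo-1-tosyl-1H-indole, via aza-ortho-quinone methide 9 (not isolated), via tribromoethyl adduct 10 (not isolated), via gem-dibromoalkene 11 (not isolated), via bromoalkyne 12 (not isolated)
Conditions: CHBr3 (5 equiv), Cs2CO3 (4 equiv), DMF, 0 °C (slow addition of 7) to rt, then 60 °C
Reagents that add atoms: none
Why: Proposed new method: Cs2CO3 deprotonates the sulfonamide of 7, chloride leaves by 1,4-elimination to give 9, and the tribromomethyl anion formed from 8 adds to the exocyclic CH2 of 9 in a rearomatising conjugate addition (C2–C3) to give 10. Base then removes a benzylic hydrogen of 10 with loss of bromide (the DDT-to-DDE type of dehydrohalogenation) to give 11, a second dehydrobromination gives 12, and the sulfonamide anion closes the pyrrole ring onto the bromine-bearing alkyne carbon (N1–C2) in a 5-endo-dig anionic cyclisation followed by protonation at C3. The closest known reactions are the (4+1) annulations of such aza-ortho-quinone methides with sulfur ylides and α-halo carbon acids to indolines, the addition of base-generated tribromomethyl anion to aldehydes and Michael acceptors, and the carbonate-promoted cyclisation of 2-(2,2-dibromovinyl)sulfonanilides to 2-bromoindoles. No stereocentre is formed. The step needs carbon capture of 9 by the tribromomethyl anion to outrun both α-elimination to dibromocarbene and N-alkylation of a second sulfonamide anion by 9; excess bromoform, a cold addition phase, slow feeding of 7, the steric shielding of the ortho-substituted sulfonamide nitrogen and the fact that the exocyclic CH2 is the only electrophilic site of 9 should secure this. Any dibromocarbene that does form can still lead to 13 by (4+1) capture to a 2,2-dibromoindoline and loss of HBr.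

**Step 8**
Reactants: 13 2,4,6-tribromo-1-tosyl-1H-indole
Product: 14 2,4,6-tribromo-1H-indole
Conditions: KOH (3 equiv), hexadecyltrimethylammonium bromide (10 mol %), THF/H2O, rt to 40 °C, in the dark
Reagents that add atoms: none
Why: Nucleophilic cleavage of the N–S bond by hydroxide under phase-transfer conditions should be easy because the tribrominated indolide is a good leaving group, and the alcohol-free medium avoids alkyl tosylates that could N-alkylate the product.

**Compound list**
1 | 4-bromo-2-nitrotoluene | Cc1ccc(Br)cc1[N+](=O)[O-] | starting material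
2 | 2,4-dibromo-6-nitrotoluene (1,5-dibromo-2-methyl-3-nitrobenzene) | Cc1c(Br)cc(Br)cc1[N+](=O)[O-] | intermediate
3 | 2,4-dibromo-6-nitrobenzyl bromide | BrCc1c(Br)cc(Br)cc1[N+](=O)[O-] | intermediate
4 | (2,4-dibromo-6-nitrophenyl)methanol | OCc1c(Br)cc(Br)cc1[N+](=O)[O-] | intermediate
5 | (2-amino-4,6-dibromophenyl)methanol | Nc1cc(Br)cc(Br)c1CO | intermediate
6 | N-[3,5-dibromo-2-(hydroxymethyl)phenyl]-4-methylbenzenesulfonamide | Cc1ccc(cc1)S(=O)(=O)Nc1cc(Br)cc(Br)c1CO | intermediate
7 | N-[3,5-dibromo-2-(chloromethyl)phenyl]-4-methylbenzenesulfonamide | Cc1ccc(cc1)S(=O)(=O)Nc1cc(Br)cc(Br)c1CCl | intermediate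
8 | bromoform | BrC(Br)Br | starting material
9 | N-(3,5-dibromo-6-methylidenecyclohexa-2,4-dien-1-ylidene)-4-methylbenzenesulfonamide (aza-ortho-quinone methide) | Cc1ccc(cc1)S(=O)(=O)N=C1C=C(Br)C=C(Br)C1=C | intermediate
10 | N-[3,5-dibromo-2-(2,2,2-tribromoethyl)phenyl]-4-methylbenzenesulfonamide | Cc1ccc(cc1)S(=O)(=O)Nc1cc(Br)cc(Br)c1CC(Br)(Br)Br | intermediate
11 | N-[3,5-dibromo-2-(2,2-dibromoethenyl)phenyl]-4-methylbenzenesulfonamide | Cc1ccc(cc1)S(=O)(=O)Nc1cc(Br)cc(Br)c1C=C(Br)Br | intermediate
12 | N-[3,5-dibromo-2-(bromoethynyl)phenyl]-4-methylbenzenesulfonamide | Cc1ccc(cc1)S(=O)(=O)Nc1cc(Br)cc(Br)c1C#CBr | intermediate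
13 | 2,4,6-tribromo-1-tosyl-1H-indole | Cc1ccc(cc1)S(=O)(=O)n1c(Br)cc2c(Br)cc(Br)cc21 | intermediate
14 | 2,4,6-tribromo-1H-indole | Brc1cc(Br)c2cc(Br)[nH]c2c1 | target

**Step count and risks**
Total steps: 8. Longest linear sequence: 8 steps (1 to 14).

Steps most likely to fail:

1. Step 7 (the proposed new method). The tribromomethyl anion may lose bromide to dibromocarbene before it is intercepted, the quinone methide may be consumed by N-alkylation and oligomerisation, or the cascade may stall before the second dehydrobromination. The fallback uses known chemistry only and sets out from 6. Oxidation of the benzylic alcohol with MnO2 in CH2Cl2 should give N-(3,5-dibromo-2-formylphenyl)-4-methylbenzenesulfonamide F1. Ramirez gem-dibromoolefination (CBr4, PPh3, CH2Cl2, 0 °C, with extra ylide to allow for the acidic N–H) should then give 11, which is isolated in this variant. The route is rejoined at 11, which Cs2CO3 in DMF at 60–80 °C should carry to 13 by the established cyclisation of 2-(2,2-dibromovinyl)sulfonanilides to 2-bromoindoles. C2 then comes from CBr4 by olefination, and the N1–C2 closure is unchanged.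

2. Step 2. Hydrogen abstraction from the hindered, electron-poor methyl group may be slow, so that a second bromination of the product competes with conversion. The fallback sets out from 2 and uses the acidity that the ortho nitro group gives the methyl group. Condensation with N,N-dimethylformamide dimethyl acetal (DMF, 110 °C, the first half of a Leimgruber–Batcho sequence) should give (E)-2-(2,4-dibromo-6-nitrophenyl)-N,N-dimethylethen-1-amine F2. Oxidative cleavage of the enamine double bond with NaIO4 in THF/H2O should give 2,4-dibromo-6-nitrobenzaldehyde F3. Reduction with NaBH4 in MeOH at 0 °C rejoins the route at 4, bypassing 3.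

3. Step 8. Hydroxide may attack C2 in competition with sulfur, or the liberated base- and light-sensitive 2-bromoindole may degrade during prolonged S–N hydrolysis. The fallback sets out from 5 and replaces tosyl by the 2-(trimethylsilyl)ethanesulfonyl group, which is removed by fluoride-triggered fragmentation and not by hydrolysis. Sulfonylation of 5 with 2-(trimethylsilyl)ethanesulfonyl chloride and pyridine in CH2Cl2 should give N-[3,5-dibromo-2-(hydroxymethyl)phenyl]-2-(trimethylsilyl)ethanesulfonamide F4. SOCl2 in CH2Cl2 should convert it to N-[3,5-dibromo-2-(chloromethyl)phenyl]-2-(trimethylsilyl)ethanesulfonamide F5. Under the conditions of step 7 (by then proven on 7), F5 should pass through four species that are not isolated: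
   - the aza-ortho-quinone methide N-(3,5-dibromo-6-methylidenecyclohexa-2,4-dien-1-ylidene)-2-(trimethylsilyl)ethanesulfonamide F6;
   - the adduct N-[3,5-dibromo-2-(2,2,2-tribromoethyl)phenyl]-2-(trimethylsilyl)ethanesulfonamide F7;
   - the alkene N-[3,5-dibromo-2-(2,2-dibromoethenyl)phenyl]-2-(trimethylsilyl)ethanesulfonamide F8;
   - the alkyne N-[3,5-dibromo-2-(bromoethynyl)phenyl]-2-(trimethylsilyl)ethanesulfonamide F9.

   The product should be 2,4,6-tribromo-1-{[2-(trimethylsilyl)ethyl]sulfonyl}-1H-indole F10. Tetrabutylammonium fluoride (Bu4NF) in THF at rt should then release the indole with loss of fluorotrimethylsilane, ethene and sulfur dioxide, rejoining the route at 14.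

**Further compounds**
F1 | step 7 | N-(3,5-dibromo-2-formylphenyl)-4-methylbenzenesulfonamide | Cc1ccc(cc1)S(=O)(=O)Nc1cc(Br)cc(Br)c1C=O
F2 | step 2 | (E)-2-(2,4-dibromo-6-nitrophenyl)-N,N-dimethylethen-1-amine | CN(C)/C=C/c1c(Br)cc(Br)cc1[N+](=O)[O-]
F3 | step 2 | 2,4-dibromo-6-nitrobenzaldehyde | O=Cc1c(Br)cc(Br)cc1[N+](=O)[O-]
F4 | step 8 | N-[3,5-dibromo-2-(hydroxymethyl)phenyl]-2-(trimethylsilyl)ethanesulfonamide | C[Si](C)(C)CCS(=O)(=O)Nc1cc(Br)cc(Br)c1CO
F5 | step 8 | N-[3,5-dibromo-2-(chloromethyl)phenyl]-2-(trimethylsilyl)ethanesulfonamide | C[Si](C)(C)CCS(=O)(=O)Nc1cc(Br)cc(Br)c1CCl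
F6 | step 8 | N-(3,5-dibromo-6-methylidenecyclohexa-2,4-dien-1-ylidene)-2-(trimethylsilyl)ethanesulfonamide | C[Si](C)(C)CCS(=O)(=O)N=C1C=C(Br)C=C(Br)C1=C
F7 | step 8 | N-[3,5-dibromo-2-(2,2,2-tribromoethyl)phenyl]-2-(trimethylsilyl)ethanesulfonamide | C[Si](C)(C)CCS(=O)(=O)Nc1cc(Br)cc(Br)c1CC(Br)(Br)Br
F8 | step 8 | N-[3,5-dibromo-2-(2,2-dibromoethenyl)phenyl]-2-(trimethylsilyl)ethanesulfonamide | C[Si](C)(C)CCS(=O)(=O)Nc1cc(Br)cc(Br)c1C=C(Br)Br
F9 | step 8 | N-[3,5-dibromo-2-(bromoethynyl)phenyl]-2-(trimethylsilyl)ethanesulfonamide | C[Si](C)(C)CCS(=O)(=O)Nc1cc(Br)cc(Br)c1C#CBr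
F10 | step 8 | 2,4,6-tribromo-1-{[2-(trimethylsilyl)ethyl]sulfonyl}-1H-indole | C[Si](C)(C)CCS(=O)(=O)n1c(Br)cc2c(Br)cc(Br)cc21
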